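**Retrosynthetic overview**
- The target is the threo-(7S,8S) 8-O-4' ether (1S,2S in propane numbering). No rings are formed; both arenes are bought intact.
- Last disconnections: benzyl ethers (hydrogenolysis) and the methyl benzoate (saponification).
- C7–aryl bond: chelation-controlled addition of a 4-benzyloxy-3-methoxyphenyl Grignard reagent to an (S)-2-aryloxy-3-benzyloxypropanal, so C8 sets C7.
- C8–O–aryl bond (key bond): visible-light Ni/Ir C–O cross-coupling of an (S)-α-hydroxy Weinreb amide with methyl 4-bromo-3,5-dimethoxybenzoate, with retention at C8.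
- C8 stereocentre: from O-benzyl-L-serine by retentive diazotisation.

Assumption: O-benzyl-L-serine (H-Ser(Bzl)-OH), methyl 4-bromo-3,5-dimethoxybenzoate and 1-(benzyloxy)-4-bromo-2-methoxybenzene are taken as commercial materials.

**Step 1**
Reactants: 1, O-benzyl-L-serine [(S)-2-amino-3-(benzyloxy)propanoic acid]
Product: 2, (S)-3-(benzyloxy)-2-hydroxypropanoic acid
Conditions: NaNO2, 1 M aq. H2SO4, 0 °C → rt
Reagents that add atoms: water, O
Why: Diazotisation of a free α-amino acid (van Slyke type) proceeds through the α-lactone (double inversion), so the hydroxyl replaces nitrogen with net retention and C2 stays S.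

**Step 2**
Reactants: 2, (S)-3-(benzyloxy)-2-hydroxypropanoic acid
Product: 3, (S)-3-(benzyloxy)-2-hydroxy-N-methoxy-N-methylpropanamide
Conditions: MeNHOMe·HCl, EDC·HCl, HOBt, NMM, CH2Cl2, 0 °C → rt
Reagents that add atoms: N,O-dimethylhydroxylamine hydrochloride, CNOC.Cl
Why: Carbodiimide amidation (Weinreb amide formation) is faster at nitrogen than at the free secondary hydroxyl and does not touch the stereocentre.

**Step 3**
Reactants: 3, (S)-3-(benzyloxy)-2-hydroxy-N-methoxy-N-methylpropanamide (1.5 equiv); 4, methyl 4-bromo-3,5-dimethoxybenzoate (1.0 equiv)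
Product: 5, methyl 4-{[(2S)-3-(benzyloxy)-1-[methoxy(methyl)amino]-1-oxopropan-2-yl]oxy}-3,5-dimethoxybenzoate
Conditions: NiCl2·glyme (10 mol%), dtbbpy (10 mol%), Ir[dF(CF3)ppy]2(dtbbpy)PF6 (1 mol%), quinuclidine (10 mol%), K2CO3, MeCN, 450 nm LEDs, 25 °C
Reagents that add atoms: none
Why: Proposed new method: Ni/photoredox C(sp2)–O cross-coupling extended to a secondary α-hydroxy amide and a 2,6-dialkoxyaryl bromide; Ni(0) adds oxidatively to the C–Br bond (activated by the para ester), the relatively acidic α-hydroxy amide binds Ni(II) as an O,O-chelating alkoxide that resists β-hydride elimination, and Ir(III)* oxidises this to Ni(III), from which C–O reductive elimination is fast and helped by steric relief at the di-ortho-substituted aryl; only the O–H bond reacts, so C2 keeps its S configuration (the amide α-C–H is less acidic than an ester's under the carbonate base); the closest known reaction type is Ni/Ir photoredox etherification of aryl bromides with simple primary and secondary alcohols.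

**Step 4**
Reactants: 5, the Weinreb amide ether from step 3
Product: 6, methyl 4-{[(2S)-1-(benzyloxy)-3-oxopropan-2-yl]oxy}-3,5-dimethoxybenzoate (α-aryloxy aldehyde, used crude at once)
Conditions: Cp2Zr(H)Cl (1.5 equiv), THF, rt, 20 min
Reagents that add atoms: none
Why: Schwartz-reagent reduction of a tertiary (Weinreb) amide stops at the aldehyde and leaves the aromatic methyl ester intact; the short, non-basic conditions protect the α-stereocentre.

**Step 5**
Reactants: 6, the (S)-aldehyde; 7, 1-(benzyloxy)-4-bromo-2-methoxybenzene (converted in situ to the arylmagnesium bromide)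
Product: 8, methyl 4-{[(1S,2S)-3-(benzyloxy)-1-[4-(benzyloxy)-3-methoxyphenyl]-1-hydroxypropan-2-yl]oxy}-3,5-dimethoxybenzoate
Conditions: 7, Mg, THF → ArMgBr (2 equiv); 6, MgBr2·OEt2 (2 equiv), CH2Cl2, −78 °C; NH4Cl quench at −78 °C
Reagents that add atoms: none
Why: Cram-chelate-controlled Grignard addition: Mg bridges the aldehyde oxygen and the C2 aryloxy oxygen (twisted out of conjugation by the two ortho methoxy groups, so a good donor), and the aryl group adds anti to CH2OBn to give the syn (threo) 1S,2S alcohol; the benzoate ester is inert at −78 °C.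

**Step 6**
Reactants: 8, the threo methyl ester
Product: 9, 4-{[(1S,2S)-3-(benzyloxy)-1-[4-(benzyloxy)-3-methoxyphenyl]-1-hydroxypropan-2-yl]oxy}-3,5-dimethoxybenzoic acid
Conditions: LiOH·H2O, THF/MeOH/H2O, rt; acidify to pH 3–4 at 0 °C
Reagents that add atoms: lithium hydroxide, [Li+].[OH-]
Why: Saponification of the methyl benzoate; the benzyl ethers, the β-aryl ether and both stereocentres (no adjacent carbonyl) are stable to mild base.

**Step 7**
Reactants: 9, the bis-benzyl ether acid
Product: 10, 4-{[(1S,2S)-1,3-dihydroxy-1-(4-hydroxy-3-methoxyphenyl)propan-2-yl]oxy}-3,5-dimethoxybenzoic acid (target)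
Conditions: H2 (1 atm), 10% Pd/C, EtOAc/EtOH, rt, stop at full conversion
Reagents that add atoms: none
Why: Hydrogenolysis of the phenolic and primary benzyl ethers is much faster under neutral conditions than C–O cleavage of the secondary benzylic alcohol, and the non-benzylic C8–O aryl ether is untouched.

**Compound list**
1 | O-benzyl-L-serine | N[C@@H](COCc1ccccc1)C(=O)O | starting material
2 | (S)-3-(benzyloxy)-2-hydroxypropanoic acid | O[C@@H](COCc1ccccc1)C(=O)O | intermediate
3 | (S)-3-(benzyloxy)-2-hydroxy-N-methoxy-N-methylpropanamide | O[C@@H](COCc1ccccc1)C(=O)N(C)OC | intermediate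
4 | methyl 4-bromo-3,5-dimethoxybenzoate | COC(=O)c1cc(OC)c(Br)c(OC)c1 | starting material
5 | methyl 4-{[(2S)-3-(benzyloxy)-1-[methoxy(methyl)amino]-1-oxopropan-2-yl]oxy}-3,5-dimethoxybenzoate | COC(=O)c1cc(OC)c(O[C@@H](COCc2ccccc2)C(=O)N(C)OC)c(OC)c1 | intermediate
6 | methyl 4-{[(2S)-1-(benzyloxy)-3-oxopropan-2-yl]oxy}-3,5-dimethoxybenzoate | COC(=O)c1cc(OC)c(O[C@@H](COCc2ccccc2)C=O)c(OC)c1 | intermediate
7 | 1-(benzyloxy)-4-bromo-2-methoxybenzene | COc1cc(Br)ccc1OCc1ccccc1 | starting material
8 | methyl 4-{[(1S,2S)-3-(benzyloxy)-1-[4-(benzyloxy)-3-methoxyphenyl]-1-hydroxypropan-2-yl]oxy}-3,5-dimethoxybenzoate | COc1cc([C@H](O)[C@H](COCc2ccccc2)Oc2c(OC)cc(C(=O)OC)cc2OC)ccc1OCc1ccccc1 | intermediate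
9 | 4-{[(1S,2S)-3-(benzyloxy)-1-[4-(benzyloxy)-3-methoxyphenyl]-1-hydroxypropan-2-yl]oxy}-3,5-dimethoxybenzoic acid | COc1cc([C@H](O)[C@H](COCc2ccccc2)Oc2c(OC)cc(C(=O)O)cc2OC)ccc1OCc1ccccc1 | intermediate
10 | 4-{[(1S,2S)-1,3-dihydroxy-1-(4-hydroxy-3-methoxyphenyl)propan-2-yl]oxy}-3,5-dimethoxybenzoic acid | COc1cc([C@H](O)[C@H](CO)Oc2c(OC)cc(C(=O)O)cc2OC)ccc1O | target

**Totals**
Total steps: 7 (Grignard formation from 7 is done in situ in step 5).
Longest linear sequence: 7 steps (1 → 10).

**Steps most likely to fail, with fallbacks**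
1. Step 3 (proposed new C–O coupling). Risks are the hindered 2,6-dimethoxyaryl–Ni intermediate, β-hydride elimination to the α-keto amide, and protodebromination. Fallback (known chemistry): form the C8–O bond by SN2 with inversion instead. O-benzyl-D-serine is diazotised to the (R)-hydroxy acid, converted to the methyl ester and then the triflate (Tf2O, 2,6-lutidine), and displaced with methyl syringate/K2CO3 in MeCN to give the (S)-aryloxy ester. Selective DIBAL-H reduction at −78 °C then gives aldehyde 6.
2. Step 5 (diastereoselectivity and aldehyde epimerisation). Competing Felkin addition or chelation through the C3 benzyloxy group would erode the threo ratio. Fallback: add the Grignard reagent to Weinreb amide 5 to give the aryl ketone, then reduce under non-chelating Felkin–Anh conditions (K-Selectride, THF, −78 °C, or NaBH4/15-crown-5), which also favours the threo alcohol.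
3. Step 7 (over-reduction of the electron-rich benzylic alcohol, or slow cleavage of the primary benzyl ether). Fallback: change the protecting-group plan to silyl ethers. This means a TBS ether on the aryl Grignard phenol and a TBDPS ether on C3 (from L-serine via methyl (S)-glycerate), finishing with fluoride (TBAF/AcOH) and LiOH so that no hydrogenation is needed.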